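The earlier runs and the new flask were computed from invented constants; scatter was added.

In this closed, stirred vessel at constant volume, starting material and partner make product while protic impurity quenches partner, and two people read the earlier runs differently.

| flask | starting material | partner | protic impurity | temperature | remark | time |
|---|---|---|---|---|---|---|
| Friday's | 10 mM | 1.1 equiv | 2.8 mM | 55 °C | run made earlier |  |
| Wednesday's | 10 mM | 1.1 equiv | 7.5 mM | 88 °C | run made earlier |  |
| violet | 10 mM | 1.10 equiv | 2.50 mM |  | at 40 °C throughout | 6.0 h |
| teal | 10 mM | 1.10 equiv | 5.00 mM |  | at 40 °C until 3.0 h, from then on at 100 °C | 6.0 h |

- Friday's (time / min: product / %, starting material / %): 10.0: 5.5, 93.9; 25.0: 10.1, 89.2; 60.0: 22.0, 78.1; 120: 41.7, 59.2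
- Wednesday's (time / min: product / %, starting material / %): 2.00: 4.8, 95.1; 5.00: 11.2, 88.8; 12.0: 25.0, 75.8; 20.0: 34.9, 65.4

(scatter of a reading: 0.3 percentage points)

- which one finishes higher in amount of product, in percent of the starting material charged ("neither" within 2 percentage points) (violet / teal / neither)
- amount of product at the end, in percent of the starting material charged, violet
- amount of product at the end, in percent of the starting material charged, teal

- steps under discussion: starting material + partner + product -> 2 product; starting material + partner -> product; partner <-> dormant form; partner + protic impurity -> quenched reagent

The clock-keeper works with the fraction of starting material left. She divides time by minus the logarithm of that fraction and calls the result the emptying time, treating the fall of starting material as a simple exponential decay. Friday's run gives 229 min from its last reading and 243 min from the one before, so the figure holds fairly steady there. Wednesday's run gives 47.1 min from its last reading. Those two runs differ in impurity as well as in temperature, but she credits temperature with the whole difference and gets an apparent activation energy of 47.2 kJ/mol, and at 40 °C her emptying time, the time in which the fraction left shrinks by a factor e, comes to 8.74 h. Her reckoning therefore leaves violet 50.3% of its starting material and gives it 49.7% product. Her emptying time for teal at 100 °C is 28.4 min, so she reckons teal's starting material down to 0.126%.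

The counter treats partner as the limiting reagent and subtracts the impurity from it, one for one. That gives Wednesday's run a ceiling of 35.0%, and its last reading stands at 34.9%. Violet's ceiling is 85.0% and teal's is 60.0%. The clock-keeper answers that Wednesday's product was still rising, from 25.0% to 34.9% over the last interval.

I take the lower number for each flask: 49.7% for violet, where the clock stands lower, and 60.0% for teal, so teal finishes higher. The forecast puts teal ahead with 36% for violet, lower than my figure, and 60% for teal, holding that “the impurity destroys partner one-for-one”.

The flask gives teal ahead, with 44.4% for violet and 67.3% for teal.

    starting material + partner + product → 2 product (k = 11.0 /M²/s, Ea = 44.0 kJ/mol)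
    starting material + partner → product (k = 0.00800 /M/s, Ea = 54.0 kJ/mol)
    partner ⇌ dormant form (K = 7.70, k = 0.00110 /s, Ea = 91.0 kJ/mol, ΔH = −18.0 kJ/mol)
    partner + protic impurity → quenched reagent (k = 0.0440 /M/s, Ea = 57.0 kJ/mol)
    (constants at 40 °C)

Teal belongs to the counter: at 6.00 h it holds 0% of its partner and 32.7% of its starting material, though 67.3% stands 7.3 percentage points above the counter's ceiling, with 14.5% of the charged impurity unquenched. Violet, well below its ceiling, belongs to the clock: 55.6% is left against her 50.3%, an emptying time of 10.2 h against 8.74 h. The neighbour, violet kept at 55 °C, shares Friday's temperature, though Friday's impurity was 2.8 mM against its 2.50 mM; Friday's 229 min reckons 20.7% left, and that flask holds 23.9% of its starting material and 76.1% product.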